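A product that nothing consumes cannot lose ground in a closed flask of constant volume, yet in Thursday's run bis adduct falls from 34.0% of the substrate charged at 0.833 d to 20.2% at 5.00 d. Substrate takes up coupling partner to give mono adduct, which takes up a second partner to give bis adduct, and something then removes the bis adduct.

in all of them: substrate 0.020 M
- Sunday's: coupling partner 0.57 equiv; run made earlier
- Thursday's: coupling partner 2.8 equiv; run made earlier
- amber: coupling partner 4.00 equiv; time 5.0 d
- violet: coupling partner 1.00 equiv; time 5.0 d

- Sunday's (time / d: bis adduct / %): 1.04: 6.9; 2.08: 6.9; 3.00: 7.1; 4.00: 6.9; 5.00: 6.6
- Thursday's (time / d: bis adduct / %): 0.417: 34.2; 0.833: 34.0; 1.25: 32.4; 2.50: 27.3; 5.00: 20.2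

(scatter of a reading: 0.5 percentage points)

- which of these holds the largest part of the substrate at the end of amber (mono adduct / substrate / bis adduct)
- which of these holds the largest part of the substrate at the end of violet (mono adduct / substrate / bis adduct)
- final bis adduct in amber, as a percentage of the substrate charged

The fall can be read as a fade constant, a pseudo-first-order decay constant, from the logarithm of those two readings: 0.125 d⁻¹. Replacing the curve by its mean level gives 0.122 d⁻¹, so little is lost by that simplification.

My own assumption is that the constant scales with the partner charged. Sunday's run allows this: scaled to its charge, the constant takes 6.9% to 6.24%, against a reading of 6.6%, each reading being good to 0.5 percentage points.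

Amber looks nearly the same as Thursday's run, but its constant becomes 0.179 d⁻¹, faster than Thursday's. If amber stands at Thursday's level at 0.833 d, a guess, it ends at 16.2%, lower than Thursday's final reading. This reckoning does not address the two questions about the largest holder.

The forecast gave mono adduct for amber, mono adduct for violet and 24% of bis adduct, expecting that “its late free partner should converge towards Thursday's”.

Amber ends at 14.2% of bis adduct, with bis adduct the largest of the three in amber and substrate in violet. Over-reaction product holds 58.4% of amber's substrate, outside the three asked. From 20.5% at 2.50 d, the scaled constant gives 13.1% at the end of amber.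

    bis adduct + by-product → side product (k = 0.00300 M⁻¹ min⁻¹)
    substrate + coupling partner → mono adduct + by-product (k = 0.0942 M⁻¹ min⁻¹)
    coupling partner + mono adduct → bis adduct + by-product (k = 0.184 M⁻¹ min⁻¹)
    coupling partner → decomposed reagent (k = 0.00107 min⁻¹)
    coupling partner + bis adduct → over-reaction product (k = 0.0765 M⁻¹ min⁻¹)

In the neighbour flask, amber with 1.60 equiv of partner, the constant scales to 0.0714 d⁻¹, so a fade of 30.0% over 5.0 d is reckoned, counted as if that flask's bis adduct stood there from the start. That flask ends with 18.8% of bis adduct and 8.54% of side product, the fade's product in the scheme, which makes side product 31.3% of the two together.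

The runs were computed with made-up constants; scatter was added.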